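**Retrosynthetic overview**
- The target is the benzylic ester of haematommic acid (ring B acid) with the C6 hydroxymethyl form of atraric acid (ring A). Both benzene rings are bought intact, so no ring is formed in the route.
- Key disconnection: the benzylic C(sp3)–O ester bond, made by a new copper-mediated coupling of a ring A benzylic pinacol boronate with the ring B carboxylic acid. This avoids a free hydroxymethyl benzoate, which would close to a phthalide.
- Ring A boronate: atraric acid, MOM protection, then ester-directed lateral lithiation–borylation of the C6 methyl only.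
- Ring B acid: orsellinic acid, benzyl ester, C3 formylation, MOM protection, hydrogenolysis.
- Last step: acidic removal of the four MOM groups.

Assumption: the target SMILES contains no stereocentre or other stereo element, so the compound is achiral and no step needs stereocontrol.

**Step 1**
Reactants: 1 methyl 2,4-dihydroxy-3,6-dimethylbenzoate (atraric acid)
Product: 3 methyl 2,4-bis(methoxymethoxy)-3,6-dimethylbenzoate, via disodium bis(phenoxide) 2 (not isolated)
Conditions: NaH (2.6 equiv), DMF, 0 °C; then MOMCl (2.6 equiv), 0 °C to rt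
Reagents that add atoms: chloromethyl methyl ether (MOMCl) COCCl
Why: Williamson-type O-alkylation of both sodium phenoxides, NaH in DMF being strong enough to break the hydrogen bond of the C2 hydroxyl to the ester; no stereocentre is formed.

**Step 2**
Reactants: 3 methyl 2,4-bis(methoxymethoxy)-3,6-dimethylbenzoate
Product: 6 methyl 2,4-bis(methoxymethoxy)-3-methyl-6-[(4,4,5,5-tetramethyl-1,3,2-dioxaborolan-2-yl)methyl]benzoate, via benzylic lithium dienolate 4 (not isolated), via lithium borate complex 5 (not isolated)
Conditions: LiN(i-Pr)2 (1.2 equiv, commercial solution), THF, −78 °C, 20 min; i-PrOBpin (1.5 equiv), −78 °C, 1 h; AcOH (1.3 equiv), −78 °C to rt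
Reagents that add atoms: 2-isopropoxy-4,4,5,5-tetramethyl-1,3,2-dioxaborolane (i-PrOBpin) CC(C)OB1OC(C)(C)C(C)(C)O1
Why: Ester-directed lateral lithiation followed by borylation: the amide base deprotonates only the C6 methyl, whose anion is a vinylogous ester enolate (the C3 methyl has no such stabilisation and the hindered methyl ester is not attacked at −78 °C), and trapping at carbon by the borate restores aromaticity.

**Step 3**
Reactants: 7 2,4-dihydroxy-6-methylbenzoic acid (orsellinic acid)
Product: 9 benzyl 2,4-dihydroxy-6-methylbenzoate, via potassium orsellinate 8 (not isolated)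
Conditions: KHCO3 (1.2 equiv), BnBr (1.05 equiv), DMF, rt, 16 h
Reagents that add atoms: benzyl bromide BrCc1ccccc1
Why: Chemoselective SN2 O-alkylation of the carboxylate, since KHCO3 deprotonates only the carboxylic acid and leaves both phenols free.

**Step 4**
Reactants: 9 benzyl 2,4-dihydroxy-6-methylbenzoate
Product: 11 benzyl 3-formyl-2,4-dihydroxy-6-methylbenzoate (benzyl haematommate), via chloro(methoxy)methyl arene 10 (not isolated)
Conditions: TiCl4 (2.5 equiv), Cl2CHOMe (1.2 equiv), CH2Cl2, −10 to 0 °C, 1 h; then 1 M aq HCl, rt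
Reagents that add atoms: dichloromethyl methyl ether COC(Cl)Cl; water O
Why: Rieche formylation (electrophilic aromatic substitution on the titanium phenoxide) should place the formyl group at C3, which is ortho to both hydroxyls and favoured by the chelated C2 hydroxyl, as in the classical route from orsellinates to haematommates; hydrolysis of 10 on work-up gives the aldehyde.

**Step 5**
Reactants: 11 benzyl 3-formyl-2,4-dihydroxy-6-methylbenzoate
Product: 13 benzyl 3-formyl-2,4-bis(methoxymethoxy)-6-methylbenzoate, via disodium bis(phenoxide) 12 (not isolated)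
Conditions: NaH (2.6 equiv), DMF, 0 °C; then MOMCl (2.8 equiv), 0 °C to rt
Reagents that add atoms: chloromethyl methyl ether (MOMCl) COCCl
Why: Williamson-type O-alkylation of both chelated phenoxides; the non-enolisable aldehyde and the benzyl ester are inert to NaH and MOMCl.

**Step 6**
Reactants: 13 benzyl 3-formyl-2,4-bis(methoxymethoxy)-6-methylbenzoate
Product: 14 3-formyl-2,4-bis(methoxymethoxy)-6-methylbenzoic acid
Conditions: H2 (1 atm), 10% Pd/C, EtOAc, rt, 30–60 min, stopped at full conversion; used at once
Reagents that add atoms: none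
Why: Catalytic hydrogenolysis of the benzyl ester C–O bond is much faster than reduction of the hindered, electron-rich aldehyde flanked by two MOM ethers, which themselves are inert.

**Step 7**
Reactants: 6 methyl 2,4-bis(methoxymethoxy)-3-methyl-6-[(4,4,5,5-tetramethyl-1,3,2-dioxaborolan-2-yl)methyl]benzoate; 14 3-formyl-2,4-bis(methoxymethoxy)-6-methylbenzoic acid
Product: 17 [2-(methoxycarbonyl)-3,5-bis(methoxymethoxy)-4-methylphenyl]methyl 3-formyl-2,4-bis(methoxymethoxy)-6-methylbenzoate, via caesium carboxylate 15 (not isolated), via benzylcopper carboxylate 16 (not isolated)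
Conditions: 14 (1.0 equiv), Cs2CO3 (1.1 equiv), MeCN, rt, 15 min; then Cu(OTf)2 (2.2 equiv), pyridine (6 equiv), 6 (1.5 equiv), 4 Å molecular sieves, MeCN, 45 °C, argon, 12 h
Reagents that add atoms: none
Why: Proposed new method: a copper-mediated Chan–Lam-type C(sp3)–O coupling of a primary benzylic pinacol boronate with a hindered carboxylate under argon, in which carbonate-assisted boron-to-copper transmetalation of 6 onto the divalent copper carboxylate formed from 15 (helped by chelation of the ortho ester carbonyl and the vinylogous-enolate character of the benzyl group) is followed by oxidation with a second equivalent of Cu(OTf)2 to the trivalent benzylcopper carboxylate 16 and inner-sphere C–O reductive elimination, so that no free benzylic cation or alkoxide (and hence no phthalide) arises and any benzyl radical from Cu–C homolysis is recaptured by divalent copper carboxylate as in Kharasch–Sosnovsky acyloxylation; the closest known reaction type is the Chan–Lam oxidative coupling (aryl boron reagents with carboxylic acids, benzylic boronic esters with N-nucleophiles), not yet shown for benzylic boron reagents with carboxylates; no stereocentre is formed.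

**Step 8**
Reactants: 17 [2-(methoxycarbonyl)-3,5-bis(methoxymethoxy)-4-methylphenyl]methyl 3-formyl-2,4-bis(methoxymethoxy)-6-methylbenzoate
Product: 18 [3,5-dihydroxy-2-(methoxycarbonyl)-4-methylphenyl]methyl 3-formyl-2,4-dihydroxy-6-methylbenzoate (target, CNP0122264.0)
Conditions: conc. HCl (10 equiv), MeOH–THF (1:1), 40 °C, 4 h
Reagents that add atoms: none
Why: Acid-catalysed acetal exchange cleaves the four MOM ethers with methanol as the formaldehyde acceptor, while the doubly ortho-substituted aroyl ester and the methyl ester are too hindered to transesterify and the benzylic C–O bond (meta to both hydroxyls, ortho to an ester) does not ionise.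

**Compound list**
1 | methyl 2,4-dihydroxy-3,6-dimethylbenzoate (atraric acid) | COC(=O)c1c(C)cc(O)c(C)c1O | starting material
2 | disodium 4-(methoxycarbonyl)-2,5-dimethylbenzene-1,3-bis(olate) (disodium salt of 1) | [Na+].[Na+].COC(=O)c1c(C)cc([O-])c(C)c1[O-] | intermediate
3 | methyl 2,4-bis(methoxymethoxy)-3,6-dimethylbenzoate | COC(=O)c1c(C)cc(OCOC)c(C)c1OCOC | intermediate
4 | methyl 6-(lithiomethyl)-2,4-bis(methoxymethoxy)-3-methylbenzoate (benzylic lithium dienolate, drawn in its C-lithio form) | [Li]Cc1cc(OCOC)c(C)c(OCOC)c1C(=O)OC | intermediate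
5 | lithium [2-(methoxycarbonyl)-3,5-bis(methoxymethoxy)-4-methylbenzyl](isopropoxy)(pinacolato)borate | [Li+].CC(C)O[B-]1(Cc2cc(OCOC)c(C)c(OCOC)c2C(=O)OC)OC(C)(C)C(C)(C)O1 | intermediate
6 | methyl 2,4-bis(methoxymethoxy)-3-methyl-6-[(4,4,5,5-tetramethyl-1,3,2-dioxaborolan-2-yl)methyl]benzoate | COC(=O)c1c(CB2OC(C)(C)C(C)(C)O2)cc(OCOC)c(C)c1OCOC | intermediate
7 | 2,4-dihydroxy-6-methylbenzoic acid (orsellinic acid) | Cc1cc(O)cc(O)c1C(=O)O | starting material
8 | potassium 2,4-dihydroxy-6-methylbenzoate (potassium orsellinate) | [K+].Cc1cc(O)cc(O)c1C(=O)[O-] | intermediate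
9 | benzyl 2,4-dihydroxy-6-methylbenzoate | Cc1cc(O)cc(O)c1C(=O)OCc1ccccc1 | intermediate
10 | benzyl 3-[chloro(methoxy)methyl]-2,4-dihydroxy-6-methylbenzoate (racemic, transient) | Cc1cc(O)c(C(Cl)OC)c(O)c1C(=O)OCc1ccccc1 | intermediate
11 | benzyl 3-formyl-2,4-dihydroxy-6-methylbenzoate (benzyl haematommate) | Cc1cc(O)c(C=O)c(O)c1C(=O)OCc1ccccc1 | intermediate
12 | disodium 4-(benzyloxycarbonyl)-2-formyl-5-methylbenzene-1,3-bis(olate) (disodium salt of 11) | [Na+].[Na+].Cc1cc([O-])c(C=O)c([O-])c1C(=O)OCc1ccccc1 | intermediate
13 | benzyl 3-formyl-2,4-bis(methoxymethoxy)-6-methylbenzoate | COCOc1cc(C)c(C(=O)OCc2ccccc2)c(OCOC)c1C=O | intermediate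
14 | 3-formyl-2,4-bis(methoxymethoxy)-6-methylbenzoic acid | COCOc1cc(C)c(C(=O)O)c(OCOC)c1C=O | intermediate
15 | caesium 3-formyl-2,4-bis(methoxymethoxy)-6-methylbenzoate | [Cs+].COCOc1cc(C)c(C(=O)[O-])c(OCOC)c1C=O | intermediate
16 | trivalent copper complex carrying the 2-(methoxycarbonyl)-3,5-bis(methoxymethoxy)-4-methylbenzyl group, the carboxylate of 14 and triflate (pyridine ligands not drawn) | COC(=O)c1c(C[Cu](OC(=O)c2c(C)cc(OCOC)c(C=O)c2OCOC)OS(=O)(=O)C(F)(F)F)cc(OCOC)c(C)c1OCOC | intermediate
17 | [2-(methoxycarbonyl)-3,5-bis(methoxymethoxy)-4-methylphenyl]methyl 3-formyl-2,4-bis(methoxymethoxy)-6-methylbenzoate | COC(=O)c1c(COC(=O)c2c(C)cc(OCOC)c(C=O)c2OCOC)cc(OCOC)c(C)c1OCOC | intermediate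
18 | [3,5-dihydroxy-2-(methoxycarbonyl)-4-methylphenyl]methyl 3-formyl-2,4-dihydroxy-6-methylbenzoate (achiral) | COC(=O)c1c(COC(=O)c2c(C)cc(O)c(C=O)c2O)cc(O)c(C)c1O | target

**Step count and risks**
Total step count: 8. Longest linear sequence: 6 steps (7 → 9 → 11 → 13 → 14 → 17 → 18).

Risky step 7 (the proposed new coupling). Boron-to-copper transfer may be slow, 6 may protodeboronate back to 3, or the benzyl group may homocouple to a bibenzyl. The fallback uses known chemistry, sets out from 3 and comes back at 17. Compound 3 is lithiated as in step 2 (LiN(i-Pr)2, THF, −78 °C) to give 4. This solution is added by cannula to 1,2-dibromotetrachloroethane (1.5 equiv) in THF at −78 °C, an electrophilic bromination of a carbanion in which inverse addition suppresses dimerisation, to give methyl 6-(bromomethyl)-2,4-bis(methoxymethoxy)-3-methylbenzoate F1. The caesium carboxylate 15 (from 14 and Cs2CO3 in DMF at rt) then displaces bromide by SN2 to give 17. An ester is formed directly, so the phthalide problem is again avoided.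

Risky step 4 (regiochemistry of the formylation, C3 against C5, and Lewis-acid stress on the benzyl ester). The fallback replaces electrophilic formylation by directed ortho-metalation, sets out from 9 and comes back at 14. Compound 9 is protected first (NaH, then MOMCl, DMF) through the disodium bis(phenoxide) F2 to give benzyl 2,4-bis(methoxymethoxy)-6-methylbenzoate F3. Hydrogenolysis (H2, Pd/C, EtOAc), here with no aldehyde present, gives 2,4-bis(methoxymethoxy)-6-methylbenzoic acid F4. Treatment with s-BuLi (2.2 equiv) and TMEDA in THF at −78 °C deprotonates the carboxylic acid and then the only ring position flanked by two MOM ethers, giving lithium 3-lithio-2,4-bis(methoxymethoxy)-6-methylbenzoate F5. DMF converts this into the dilithium hemiaminal alkoxide F6, and an AcOH quench releases 14 with the formyl group unambiguously at C3.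

Risky step 6 (over-reduction of the aldehyde to the alcohol or methyl group during hydrogenolysis, a known reaction of haematommates on Pd). The fallback changes the ester protecting group so that no reductant is needed, sets out from 7 and comes back at 14. The potassium salt 8 is alkylated with allyl bromide (KHCO3, DMF, rt) to give allyl 2,4-dihydroxy-6-methylbenzoate F7. Rieche formylation as in step 4 gives, through allyl 3-[chloro(methoxy)methyl]-2,4-dihydroxy-6-methylbenzoate F8, allyl 3-formyl-2,4-dihydroxy-6-methylbenzoate F9. NaH and MOMCl give, through the disodium bis(phenoxide) F10, allyl 3-formyl-2,4-bis(methoxymethoxy)-6-methylbenzoate F11. Pd(PPh3)4 (3 mol %) and morpholine (3 equiv) in THF at rt then transfer the allyl group to the amine by zerovalent-palladium π-allyl chemistry (Tsuji–Trost deallylation), giving the morpholinium carboxylate F12, and a pH 4 work-up gives 14.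

**Further compounds**
F1 | step 7 | methyl 6-(bromomethyl)-2,4-bis(methoxymethoxy)-3-methylbenzoate | COC(=O)c1c(CBr)cc(OCOC)c(C)c1OCOC
F2 | step 4 | disodium 4-(benzyloxycarbonyl)-5-methylbenzene-1,3-bis(olate) (disodium salt of 9) | [Na+].[Na+].Cc1cc([O-])cc([O-])c1C(=O)OCc1ccccc1
F3 | step 4 | benzyl 2,4-bis(methoxymethoxy)-6-methylbenzoate | COCOc1cc(C)c(C(=O)OCc2ccccc2)c(OCOC)c1
F4 | step 4 | 2,4-bis(methoxymethoxy)-6-methylbenzoic acid | COCOc1cc(C)c(C(=O)O)c(OCOC)c1
F5 | step 4 | lithium 3-lithio-2,4-bis(methoxymethoxy)-6-methylbenzoate | [Li+].[Li]c1c(OCOC)cc(C)c(C(=O)[O-])c1OCOC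
F6 | step 4 | dilithium 3-[(dimethylamino)(oxido)methyl]-2,4-bis(methoxymethoxy)-6-methylbenzoate | [Li+].[Li+].CN(C)C([O-])c1c(OCOC)cc(C)c(C(=O)[O-])c1OCOC
F7 | step 6 | allyl 2,4-dihydroxy-6-methylbenzoate | C=CCOC(=O)c1c(C)cc(O)cc1O
F8 | step 6 | allyl 3-[chloro(methoxy)methyl]-2,4-dihydroxy-6-methylbenzoate | C=CCOC(=O)c1c(C)cc(O)c(C(Cl)OC)c1O
F9 | step 6 | allyl 3-formyl-2,4-dihydroxy-6-methylbenzoate | C=CCOC(=O)c1c(C)cc(O)c(C=O)c1O
F10 | step 6 | disodium salt of F9 (bis-phenoxide) | [Na+].[Na+].C=CCOC(=O)c1c(C)cc([O-])c(C=O)c1[O-]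
F11 | step 6 | allyl 3-formyl-2,4-bis(methoxymethoxy)-6-methylbenzoate | C=CCOC(=O)c1c(C)cc(OCOC)c(C=O)c1OCOC
F12 | step 6 | morpholinium 3-formyl-2,4-bis(methoxymethoxy)-6-methylbenzoate | C1COCC[NH2+]1.COCOc1cc(C)c(C(=O)[O-])c(OCOC)c1C=O
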